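| flask | starting complex | incoming ligand | protic impurity | remark | time |
|---|---|---|---|---|---|
| gamma | 2.7 M | 1.62 M | 0.135 M | the very flask that is asked about, followed so far |  |
| epsilon | 2.7 M | 1.1 M | 0.135 M | run made earlier |  |
| flask | 2.7 M | 1.62 M | 0.135 M |  | 20 h |

- gamma (time / h: starting complex / %, complex with one exchanged / %, complex with two exchanged / %): 0.833: 50.1, 39.2, 5.8; 2.00: 49.9, 39.6, 5.8; 4.00: 49.6, 40.0, 5.5; 10.0: 49.5, 39.1, 5.3
- epsilon (time / h: starting complex / %, complex with one exchanged / %, complex with two exchanged / %): 2.00: 61.4, 31.1, 2.4; 4.00: 61.0, 30.6, 2.4; 6.00: 61.4, 31.1, 1.9; 8.00: 61.4, 30.9, 2.9

(standard deviation of a reading: 0.3 percentage points)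

- the earlier runs were read with a standard deviation of 0.3 percentage points
- the reaction counts as stopped when no species that holds the starting complex changes by six tenths of a point or more over the second half of the time

- the state of affairs at 20 h: stopped, and by what, or still going (the incoming ligand has run out first / it is still moving / all of the starting complex has reacted / forward and back rates have come level)
- part of the starting complex gone at 20 h
- the complex with one exchanged standing at 20 h, as a percentage of the starting complex charged
- the complex with two exchanged standing at 20 h, as a percentage of the starting complex charged

I read the gamma flask at 2.00 h and again at 10.0 h: its starting complex moves by 0.4 percentage points, against a scatter of 0.3 points, so I freeze the run at its means. Gamma stands at 49.8% starting complex, 39.5% complex with one exchanged and 5.60% complex with two exchanged. The gap of 5.15% matches the impurity charge, 5.00% of the complex charged.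

Incoming ligand bound in these complexes leaves free ligand equal to 9.32% of the starting complex charged, so by these readings it has not run out. I therefore read gamma as two balanced exchanges. Dividing one balance by the other cancels the free ligands and leaves the exchange quotient, c(complex with one exchanged)² / [c(starting complex) · c(complex with two exchanged)], the comproportionation constant: 5.59. For 20 h I commit to the means, a conversion of 50.2%.

The weak link is the smallest reading. So I run the quotient backwards on epsilon, which was charged with less incoming ligand than gamma: it asks for 2.79% complex with two exchanged, and the epsilon readings lie between 1.9% and 2.9%.

The forecast says forward and back rates have come level, with 50.2% gone, 39.5% and 5.6%: “So this is equilibrium”.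

The flask gives forward and back rates have come level, with 50.2% gone, 39.7% and 5.54%.

    starting complex + incoming ligand ⇌ leaving ligand + complex with one exchanged (K = 4.40, k = 9.30 × 10⁻⁴ M⁻¹ s⁻¹)
    protic impurity + starting complex → quenched substrate (k = 0.00580 M⁻¹ s⁻¹)
    complex with one exchanged + incoming ligand ⇌ leaving ligand + complex with two exchanged (K = 0.770, k = 0.00200 M⁻¹ s⁻¹)

These values give a quotient of 5.71, and neither free ligand nor the 5.00% of quenched substrate enters it. In the flask at 20 h, the backward run of the second exchange is part of what keeps complex with one exchanged at 39.7%: the same run without it holds 0.750% of that complex, and its state of affairs is a different one. The same flask charged with 0.34 M of protic impurity holds 43.3% starting complex and 38.2% complex with one exchanged at 20 h, so the quotient asks for 6.03% complex with two exchanged; that flask gives 5.89%.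

The numbers in the tables were computed for substances that don't exist; the scatter is artificial.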